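## Retrosynthetic overview

1. The ten-membered carbocycle is closed last, at C1–C2, by an intramolecular CrCl2/NiCl2 (Nozaki–Hiyama–Kishi) coupling of a (Z)-vinyl iodide with the C1 aldehyde; diimide then saturates C2=C3 and the C1 carbinol is oxidised to the ketone.
2. The 13-acetoxy-7(11)-butenolide comes from an α-methylene-γ-butyrolactone by dihydroxylation, C13 acetylation and syn-dehydration; the C8 tiglate goes on before the dehydration.
3. Key disconnection C7–C8: intermolecular zinc Barbier allylation of aldehyde 10 (C8, C9, C10, C14, C1) with 3-(bromomethyl)butenolide 20 (C2–C7, C11–C13, C15), which also sets C8.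
4. 10 comes from (S)-lactic acid (Seebach alkylation sets C10); 20 comes from (E)-3-methylpent-2-en-4-yn-1-ol (lipase resolution sets C6, hydroxyl-directed epoxidation sets C4/C5, ring-closing metathesis builds the furanone).
5. Ring order: oxirane, then five-membered lactone, then ten-membered carbocycle.

Assumption: positions are numbered C1–C15 as in the germacrane skeleton of the target (C12 lactone carbonyl, C13 the CH2OAc carbon, C14/C15 the methyls on C10/C4), which makes the target (4R,5R,6S,8S,10R), and (E)-3-methylpent-2-en-4-yn-1-ol is bought as the pure E isomer.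

## Route

### Fragment B (aldehyde 10)

Step 1
Reactants: 1 (S)-lactic acid; 2 pivalaldehyde
Product: 3 (2S,5S)-2-tert-butyl-5-methyl-1,3-dioxolan-4-one
Conditions: TsOH·H2O (cat.), H2SO4 (cat.), pentane, reflux, Dean–Stark; recrystallisation
Reagents that add atoms: none
Why: Acid-catalysed acetalisation (Seebach self-regeneration of stereocentres) gives the cis-dioxolanone, the new acetal centre (2S) being set under thermodynamic control by the lactate centre.

Step 2
Reactants: 3 (2S,5S)-2-tert-butyl-5-methyl-1,3-dioxolan-4-one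
Product: 5 (2S,5R)-2-tert-butyl-5-methyl-5-(prop-2-enyl)-1,3-dioxolan-4-one, via lithium enolate 4 (not isolated)
Conditions: LDA, THF, −78 °C; allyl bromide, −78 → −20 °C
Reagents that add atoms: allyl bromide, C=CCBr
Why: Enolate alkylation in which allyl bromide enters anti to the tert-butyl group, so the quaternary centre (future C10) is formed with high diastereoselectivity.

Step 3
Reactants: 5 (2S,5R)-2-tert-butyl-5-methyl-5-(prop-2-enyl)-1,3-dioxolan-4-one
Product: 6 (R)-2-methylpent-4-ene-1,2-diol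
Conditions: LiAlH4, Et2O, 0 °C → rt
Reagents that add atoms: none
Why: Hydride reduction of the lactone carbonyl with collapse of the acetal releases the 1,2-diol without touching the quaternary stereocentre.

Step 4
Reactants: 6 (R)-2-methylpent-4-ene-1,2-diol
Product: 7 (R)-1-[(4-methoxybenzyl)oxy]-2-methylpent-4-en-2-ol
Conditions: NaH (1.05 equiv), THF/DMF, 0 °C; 4-methoxybenzyl chloride, tetrabutylammonium iodide (cat.), 0 °C → rt
Reagents that add atoms: 4-methoxybenzyl chloride, COc1ccc(CCl)cc1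
Why: Williamson etherification is selective for the primary alkoxide over the hindered tertiary one.

Step 5
Reactants: 7 (R)-1-[(4-methoxybenzyl)oxy]-2-methylpent-4-en-2-ol
Product: 8 (R)-1-[(4-methoxybenzyl)oxy]-2-methylpent-4-en-2-yl acetate
Conditions: Ac2O, DMAP, Et3N, CH2Cl2, rt → 40 °C
Reagents that add atoms: acetic anhydride, CC(=O)OC(C)=O
Why: DMAP-catalysed acylation installs the tertiary C10 acetate early, while the alcohol is unhindered and no base-sensitive group is present.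

Step 6
Reactants: 8 (R)-1-[(4-methoxybenzyl)oxy]-2-methylpent-4-en-2-yl acetate
Product: 10 (R)-1-[(4-methoxybenzyl)oxy]-2-methyl-4-oxobutan-2-yl acetate, via vicinal diol 9 (not isolated)
Conditions: OsO4 (2 mol%), NaIO4, 2,6-lutidine, dioxane/H2O, rt; used crude
Reagents that add atoms: osmium tetroxide, O=[Os](=O)(=O)=O; sodium periodate, [Na+].[O-]I(=O)(=O)=O
Why: Lemieux–Johnson oxidative cleavage of the terminal alkene gives the C8 aldehyde under near-neutral conditions that spare the PMB ether and the β-acetoxy group.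

### Fragment A (allylic bromide 20)

Step 7
Reactants: 11 (E)-3-methylpent-2-en-4-yn-1-ol
Product: 13 (E)-3-methyl-5-(trimethylsilyl)pent-2-en-4-yn-1-ol, via bis-silyl compound 12 (not isolated)
Conditions: EtMgBr (2.2 equiv), THF, 0 °C → rt; Me3SiCl (2.3 equiv); then 1 M HCl, 0 °C
Reagents that add atoms: chlorotrimethylsilane, C[Si](C)(C)Cl
Why: Double deprotonation and silylation followed by selective hydrolysis of the labile O–Si bond caps the alkyne, which must stay inert in the later metathesis.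

Step 8
Reactants: 13 (E)-3-methyl-5-(trimethylsilyl)pent-2-en-4-yn-1-ol
Product: 14 (E)-3-methyl-5-(trimethylsilyl)pent-2-en-4-ynal
Conditions: MnO2 (activated, excess), CH2Cl2, rt
Reagents that add atoms: none
Why: Chemoselective allylic oxidation with retention of the E-alkene geometry.

Step 9
Reactants: 14 (E)-3-methyl-5-(trimethylsilyl)pent-2-en-4-ynal
Product: 15 rac-(E)-5-methyl-7-(trimethylsilyl)hepta-1,4-dien-6-yn-3-ol
Conditions: CH2=CHMgBr, THF, −78 °C; aq. NH4Cl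
Reagents that add atoms: vinylmagnesium bromide, C=C[Mg]Br
Why: 1,2-Addition of the Grignard reagent to the enal introduces C7 and the C6 carbinol (racemic at this stage).

Step 10
Reactants: 15 rac-(E)-5-methyl-7-(trimethylsilyl)hepta-1,4-dien-6-yn-3-ol
Product: 16 (S,E)-5-methyl-7-(trimethylsilyl)hepta-1,4-dien-6-yn-3-ol
Conditions: immobilised Candida antarctica lipase B, vinyl acetate, hexane, 30 °C, to ca. 55% conversion; chromatography
Reagents that add atoms: none
Why: Lipase-catalysed kinetic resolution (Kazlauskas rule, vinyl as the medium group) acetylates the R enantiomer and leaves the S alcohol, which fixes C6.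

Step 11
Reactants: 16 (S,E)-5-methyl-7-(trimethylsilyl)hepta-1,4-dien-6-yn-3-ol
Product: 17 (S)-1-[(2R,3R)-3-methyl-3-(trimethylsilylethynyl)oxiran-2-yl]prop-2-en-1-ol
Conditions: mCPBA, NaHCO3, CH2Cl2, 0 °C
Reagents that add atoms: 3-chloroperoxybenzoic acid, OOC(=O)c1cccc(Cl)c1
Why: Hydroxyl-directed Prilezhaev epoxidation of the trisubstituted alkene, in which A(1,3) strain with the cis methyl group fixes the reactive conformer so that oxygen is delivered syn to OH and the threo (4R,5R) epoxide results.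

Step 12
Reactants: 17 (S)-1-[(2R,3R)-3-methyl-3-(trimethylsilylethynyl)oxiran-2-yl]prop-2-en-1-ol; 18 2-(bromomethyl)prop-2-enoic acid
Product: 19 (S)-1-[(2R,3R)-3-methyl-3-(trimethylsilylethynyl)oxiran-2-yl]prop-2-enyl 2-(bromomethyl)prop-2-enoate
Conditions: DCC, DMAP (5 mol%), CH2Cl2, 0 °C
Reagents that add atoms: none
Why: Steglich esterification proceeds with retention at C6 and brings in C11, C12 and C13.

Step 13
Reactants: 19 (S)-1-[(2R,3R)-3-methyl-3-(trimethylsilylethynyl)oxiran-2-yl]prop-2-enyl 2-(bromomethyl)prop-2-enoate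
Product: 20 (S)-3-(bromomethyl)-5-[(2R,3R)-3-methyl-3-(trimethylsilylethynyl)oxiran-2-yl]furan-2(5H)-one
Conditions: second-generation Grubbs catalyst (5 mol%), CH2Cl2, 40 °C, 5 mM
Reagents that add atoms: none
Why: Ring-closing metathesis of the vinyl group with the acrylate forms the five-membered butenolide, the silyl-capped alkyne and the allylic bromide being tolerated.

### Coupling and endgame

Step 14
Reactants: 20 (S)-3-(bromomethyl)-5-[(2R,3R)-3-methyl-3-(trimethylsilylethynyl)oxiran-2-yl]furan-2(5H)-one; 10 (R)-1-[(4-methoxybenzyl)oxy]-2-methyl-4-oxobutan-2-yl acetate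
Product: 22 (4R,5R,6S,7R,8S,10R)-10-acetoxy-4,5-epoxy-8-hydroxy-1-[(4-methoxybenzyl)oxy]-2-(trimethylsilyl)-1,2-secogermacr-11(13)-en-2-yn-12,6-olide, via allylzinc bromide 21 (not isolated)
Conditions: Zn dust, THF/sat. aq. NH4Cl, 0 °C → rt
Reagents that add atoms: none
Why: Barbier-type carbonyl allylation in which the allylzinc reagent reacts through its γ-carbon (C7) on the face anti to the C6 oxiranyl group via a chair transition state with the aldehyde chain equatorial, which forms C7–C8, sets C8 as S (C7 as R) and leaves the α-methylene lactone.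

Step 15
Reactants: 22 (4R,5R,6S,7R,8S,10R)-10-acetoxy-4,5-epoxy-8-hydroxy-1-[(4-methoxybenzyl)oxy]-2-(trimethylsilyl)-1,2-secogermacr-11(13)-en-2-yn-12,6-olide
Product: 23 (4R,5R,6S,7R,8S,10R,11R)-10-acetoxy-4,5-epoxy-8,11,13-trihydroxy-1-[(4-methoxybenzyl)oxy]-2-(trimethylsilyl)-1,2-secogermacr-2-yn-12,6-olide
Conditions: K2OsO4·2H2O (5 mol%), NMO, acetone/H2O, rt
Reagents that add atoms: N-methylmorpholine N-oxide, C[N+]1([O-])CCOCC1; water, O
Why: Upjohn dihydroxylation of the only alkene in the molecule, OsO4 adding to the exocyclic methylene anti to the C7 side chain so that the tertiary C11 hydroxyl (11R) ends up cis to H7.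

Step 16
Reactants: 23 (4R,5R,6S,7R,8S,10R,11R)-10-acetoxy-4,5-epoxy-8,11,13-trihydroxy-1-[(4-methoxybenzyl)oxy]-2-(trimethylsilyl)-1,2-secogermacr-2-yn-12,6-olide
Product: 24 (4R,5R,6S,7R,8S,10R,11R)-10,13-diacetoxy-4,5-epoxy-8,11-dihydroxy-1-[(4-methoxybenzyl)oxy]-2-(trimethylsilyl)-1,2-secogermacr-2-yn-12,6-olide
Conditions: AcCl (1.1 equiv), 2,4,6-collidine, CH2Cl2, −78 °C
Reagents that add atoms: acetyl chloride, CC(Cl)=O
Why: Low-temperature acylation with a hindered pyridine base differentiates the primary C13 hydroxyl from the secondary C8 and tertiary C11 hydroxyls.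

Step 17
Reactants: 24 (4R,5R,6S,7R,8S,10R,11R)-10,13-diacetoxy-4,5-epoxy-8,11-dihydroxy-1-[(4-methoxybenzyl)oxy]-2-(trimethylsilyl)-1,2-secogermacr-2-yn-12,6-olide
Product: 25 (4R,5R,6S,7R,8S,10R,11R)-10,13-diacetoxy-4,5-epoxy-11-hydroxy-1-[(4-methoxybenzyl)oxy]-8-tigloyloxy-2-(trimethylsilyl)-1,2-secogermacr-2-yn-12,6-olide
Conditions: tigloyl chloride, DMAP, Et3N, CH2Cl2, 0 °C → rt
Reagents that add atoms: tigloyl chloride, C/C=C(\C)C(Cl)=O
Why: DMAP-catalysed acylation of the secondary C8 alcohol (the tertiary α-hydroxy lactone does not react) installs the tiglate and blocks any lactone migration to O8.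

Step 18
Reactants: 25 (4R,5R,6S,7R,8S,10R,11R)-10,13-diacetoxy-4,5-epoxy-11-hydroxy-1-[(4-methoxybenzyl)oxy]-8-tigloyloxy-2-(trimethylsilyl)-1,2-secogermacr-2-yn-12,6-olide
Product: 27 (4R,5R,6S,8S,10R)-10,13-diacetoxy-4,5-epoxy-1-[(4-methoxybenzyl)oxy]-8-tigloyloxy-2-(trimethylsilyl)-1,2-secogermacr-7(11)-en-2-yn-12,6-olide, via sulfamate ester 26 (not isolated)
Conditions: Burgess reagent, benzene, 50 °C
Reagents that add atoms: none
Why: Burgess dehydration, a syn-elimination of the tertiary sulfamate with the cis-disposed H7, gives the conjugated tetrasubstituted C7=C11 butenolide in preference to an enol acetate and removes the temporary C7 and C11 stereocentres.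

Step 19
Reactants: 27 (4R,5R,6S,8S,10R)-10,13-diacetoxy-4,5-epoxy-1-[(4-methoxybenzyl)oxy]-8-tigloyloxy-2-(trimethylsilyl)-1,2-secogermacr-7(11)-en-2-yn-12,6-olide
Product: 28 (4R,5R,6S,8S,10R)-10,13-diacetoxy-4,5-epoxy-2-iodo-1-[(4-methoxybenzyl)oxy]-8-tigloyloxy-1,2-secogermacr-7(11)-en-2-yn-12,6-olide
Conditions: N-iodosuccinimide, AgNO3 (20 mol%), acetone, rt, dark
Reagents that add atoms: N-iodosuccinimide, O=C1CCC(=O)N1I
Why: Silver-catalysed iododesilylation converts the alkynylsilane directly into the 1-iodoalkyne under neutral conditions that spare the epoxide and the esters.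

Step 20
Reactants: 28 (4R,5R,6S,8S,10R)-10,13-diacetoxy-4,5-epoxy-2-iodo-1-[(4-methoxybenzyl)oxy]-8-tigloyloxy-1,2-secogermacr-7(11)-en-2-yn-12,6-olide
Product: 29 (2Z,4R,5R,6S,8S,10R)-10,13-diacetoxy-4,5-epoxy-2-iodo-1-[(4-methoxybenzyl)oxy]-8-tigloyloxy-1,2-secogermacra-2,7(11)-dien-12,6-olide
Conditions: KO2CN=NCO2K, AcOH, pyridine/MeOH, rt
Reagents that add atoms: none
Why: Diimide cis-reduction of the iodoalkyne gives the (Z)-vinyl iodide while the tri- and tetrasubstituted conjugated alkenes are untouched.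

Step 21
Reactants: 29 (2Z,4R,5R,6S,8S,10R)-10,13-diacetoxy-4,5-epoxy-2-iodo-1-[(4-methoxybenzyl)oxy]-8-tigloyloxy-1,2-secogermacra-2,7(11)-dien-12,6-olide
Product: 30 (2Z,4R,5R,6S,8S,10R)-10,13-diacetoxy-4,5-epoxy-1-hydroxy-2-iodo-8-tigloyloxy-1,2-secogermacra-2,7(11)-dien-12,6-olide
Conditions: DDQ, CH2Cl2/pH 7 buffer, 0 °C
Reagents that add atoms: none
Why: Oxidative PMB cleavage under buffered neutral conditions frees the C1 alcohol without acyl migration from the neighbouring tertiary acetate.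

Step 22
Reactants: 30 (2Z,4R,5R,6S,8S,10R)-10,13-diacetoxy-4,5-epoxy-1-hydroxy-2-iodo-8-tigloyloxy-1,2-secogermacra-2,7(11)-dien-12,6-olide
Product: 31 (2Z,4R,5R,6S,8S,10R)-10,13-diacetoxy-4,5-epoxy-2-iodo-1-oxo-8-tigloyloxy-1,2-secogermacra-2,7(11)-dien-12,6-olide
Conditions: Dess–Martin periodinane, NaHCO3, CH2Cl2, 0 °C → rt
Reagents that add atoms: none
Why: Dess–Martin oxidation gives the non-enolisable α-acetoxy aldehyde, which is used at once.

Step 23
Reactants: 31 (2Z,4R,5R,6S,8S,10R)-10,13-diacetoxy-4,5-epoxy-2-iodo-1-oxo-8-tigloyloxy-1,2-secogermacra-2,7(11)-dien-12,6-olide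
Product: 33 (2Z,4R,5R,6S,8S,10R)-10,13-diacetoxy-4,5-epoxy-1-hydroxy-8-tigloyloxygermacra-2,7(11)-dien-12,6-olide (both C1 epimers), via vinylchromium species 32 (not isolated)
Conditions: CrCl2 (15 equiv), NiCl2 (0.1 equiv), degassed DMSO/THF, rt, 2 mM, slow addition
Reagents that add atoms: none
Why: Intramolecular Nozaki–Hiyama–Kishi coupling under high dilution closes the ten-membered ring with retention of the Z-alkene, the new C1 carbinol centre forming as an inconsequential mixture.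

Step 24
Reactants: 33 (2Z,4R,5R,6S,8S,10R)-10,13-diacetoxy-4,5-epoxy-1-hydroxy-8-tigloyloxygermacra-2,7(11)-dien-12,6-olide (both C1 epimers)
Product: 34 (4R,5R,6S,8S,10R)-10,13-diacetoxy-4,5-epoxy-1-hydroxy-8-tigloyloxygermacr-7(11)-en-12,6-olide (both C1 epimers)
Conditions: KO2CN=NCO2K, AcOH, MeOH/CH2Cl2, rt
Reagents that add atoms: none
Why: Diimide reduction saturates the strained cis-disubstituted ring alkene selectively and leaves the oxirane, the tiglate and the tetrasubstituted butenolide intact.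

Step 25
Reactants: 34 (4R,5R,6S,8S,10R)-10,13-diacetoxy-4,5-epoxy-1-hydroxy-8-tigloyloxygermacr-7(11)-en-12,6-olide (both C1 epimers)
Product: 35 (4R,5R,6S,8S,10R)-10,13-diacetoxy-4,5-epoxy-1-oxo-8-tigloyloxygermacr-7(11)-en-12,6-olide (CNP0175424.1)
Conditions: Dess–Martin periodinane, NaHCO3, CH2Cl2, rt
Reagents that add atoms: none
Why: Dess–Martin oxidation of the C1 carbinol (both epimers converge) gives the ketone and hence the target.

## Compound list

1 | (S)-lactic acid | C[C@H](O)C(=O)O | starting material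
2 | pivalaldehyde | CC(C)(C)C=O | starting material
3 | (2S,5S)-2-tert-butyl-5-methyl-1,3-dioxolan-4-one | C[C@@H]1O[C@H](C(C)(C)C)OC1=O | intermediate
4 | lithium enolate of 3 | CC1=C(O[Li])O[C@@H](C(C)(C)C)O1 | intermediate
5 | (2S,5R)-2-tert-butyl-5-methyl-5-(prop-2-enyl)-1,3-dioxolan-4-one | C[C@]1(CC=C)O[C@H](C(C)(C)C)OC1=O | intermediate
6 | (R)-2-methylpent-4-ene-1,2-diol | C[C@](CO)(CC=C)O | intermediate
7 | (R)-1-[(4-methoxybenzyl)oxy]-2-methylpent-4-en-2-ol | C[C@](COCc1ccc(OC)cc1)(CC=C)O | intermediate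
8 | (R)-1-[(4-methoxybenzyl)oxy]-2-methylpent-4-en-2-yl acetate | C[C@](COCc1ccc(OC)cc1)(CC=C)OC(C)=O | intermediate
9 | (2R)-4,5-dihydroxy-1-[(4-methoxybenzyl)oxy]-2-methylpentan-2-yl acetate (C4 epimers) | C[C@](COCc1ccc(OC)cc1)(CC(O)CO)OC(C)=O | intermediate
10 | (R)-1-[(4-methoxybenzyl)oxy]-2-methyl-4-oxobutan-2-yl acetate (fragment B) | C[C@](COCc1ccc(OC)cc1)(CC=O)OC(C)=O | intermediate
11 | (E)-3-methylpent-2-en-4-yn-1-ol | OC/C=C(\C)C#C | starting material
12 | (E)-trimethyl{[3-methyl-5-(trimethylsilyl)pent-2-en-4-yn-1-yl]oxy}silane | C[Si](C)(C)OC/C=C(\C)C#C[Si](C)(C)C | intermediate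
13 | (E)-3-methyl-5-(trimethylsilyl)pent-2-en-4-yn-1-ol | OC/C=C(\C)C#C[Si](C)(C)C | intermediate
14 | (E)-3-methyl-5-(trimethylsilyl)pent-2-en-4-ynal | O=C/C=C(\C)C#C[Si](C)(C)C | intermediate
15 | rac-(E)-5-methyl-7-(trimethylsilyl)hepta-1,4-dien-6-yn-3-ol | C=CC(O)/C=C(\C)C#C[Si](C)(C)C | intermediate
16 | (S,E)-5-methyl-7-(trimethylsilyl)hepta-1,4-dien-6-yn-3-ol | C=C[C@H](O)/C=C(\C)C#C[Si](C)(C)C | intermediate
17 | (S)-1-[(2R,3R)-3-methyl-3-(trimethylsilylethynyl)oxiran-2-yl]prop-2-en-1-ol | C[Si](C)(C)C#C[C@@]1(C)O[C@@H]1[C@@H](O)C=C | intermediate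
18 | 2-(bromomethyl)prop-2-enoic acid | C=C(CBr)C(=O)O | starting material
19 | (S)-1-[(2R,3R)-3-methyl-3-(trimethylsilylethynyl)oxiran-2-yl]prop-2-enyl 2-(bromomethyl)prop-2-enoate | C[Si](C)(C)C#C[C@@]1(C)O[C@@H]1[C@@H](OC(=O)C(=C)CBr)C=C | intermediate
20 | (S)-3-(bromomethyl)-5-[(2R,3R)-3-methyl-3-(trimethylsilylethynyl)oxiran-2-yl]furan-2(5H)-one (fragment A) | C[Si](C)(C)C#C[C@@]1(C)O[C@@H]1[C@H]2OC(=O)C(CBr)=C2 | intermediate
21 | allylzinc bromide derived from 20 | C[Si](C)(C)C#C[C@@]1(C)O[C@@H]1[C@H]2OC(=O)C(C[Zn]Br)=C2 | intermediate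
22 | (4R,5R,6S,7R,8S,10R)-10-acetoxy-4,5-epoxy-8-hydroxy-1-[(4-methoxybenzyl)oxy]-2-(trimethylsilyl)-1,2-secogermacr-11(13)-en-2-yn-12,6-olide | COc1ccc(COC[C@](C)(OC(C)=O)C[C@H](O)[C@@H]2[C@H](OC(=O)C2=C)[C@H]3O[C@]3(C)C#C[Si](C)(C)C)cc1 | intermediate
23 | (4R,5R,6S,7R,8S,10R,11R)-10-acetoxy-4,5-epoxy-8,11,13-trihydroxy-1-[(4-methoxybenzyl)oxy]-2-(trimethylsilyl)-1,2-secogermacr-2-yn-12,6-olide | COc1ccc(COC[C@](C)(OC(C)=O)C[C@H](O)[C@@H]2[C@H](OC(=O)[C@]2(O)CO)[C@H]3O[C@]3(C)C#C[Si](C)(C)C)cc1 | intermediate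
24 | (4R,5R,6S,7R,8S,10R,11R)-10,13-diacetoxy-4,5-epoxy-8,11-dihydroxy-1-[(4-methoxybenzyl)oxy]-2-(trimethylsilyl)-1,2-secogermacr-2-yn-12,6-olide | COc1ccc(COC[C@](C)(OC(C)=O)C[C@H](O)[C@@H]2[C@H](OC(=O)[C@]2(O)COC(C)=O)[C@H]3O[C@]3(C)C#C[Si](C)(C)C)cc1 | intermediate
25 | (4R,5R,6S,7R,8S,10R,11R)-10,13-diacetoxy-4,5-epoxy-11-hydroxy-1-[(4-methoxybenzyl)oxy]-8-tigloyloxy-2-(trimethylsilyl)-1,2-secogermacr-2-yn-12,6-olide | COc1ccc(COC[C@](C)(OC(C)=O)C[C@H](OC(=O)/C(C)=C/C)[C@@H]2[C@H](OC(=O)[C@]2(O)COC(C)=O)[C@H]3O[C@]3(C)C#C[Si](C)(C)C)cc1 | intermediate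
26 | triethylammonium salt of the C11 O-(N-methoxycarbonylsulfamate) of 25 | COc1ccc(COC[C@](C)(OC(C)=O)C[C@H](OC(=O)/C(C)=C/C)[C@@H]2[C@H](OC(=O)[C@]2(OS(=O)(=O)[N-]C(=O)OC)COC(C)=O)[C@H]3O[C@]3(C)C#C[Si](C)(C)C)cc1.CC[NH+](CC)CC | intermediate
27 | (4R,5R,6S,8S,10R)-10,13-diacetoxy-4,5-epoxy-1-[(4-methoxybenzyl)oxy]-8-tigloyloxy-2-(trimethylsilyl)-1,2-secogermacr-7(11)-en-2-yn-12,6-olide | COc1ccc(COC[C@](C)(OC(C)=O)C[C@H](OC(=O)/C(C)=C/C)C2=C(COC(C)=O)C(=O)O[C@@H]2[C@H]3O[C@]3(C)C#C[Si](C)(C)C)cc1 | intermediate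
28 | (4R,5R,6S,8S,10R)-10,13-diacetoxy-4,5-epoxy-2-iodo-1-[(4-methoxybenzyl)oxy]-8-tigloyloxy-1,2-secogermacr-7(11)-en-2-yn-12,6-olide | COc1ccc(COC[C@](C)(OC(C)=O)C[C@H](OC(=O)/C(C)=C/C)C2=C(COC(C)=O)C(=O)O[C@@H]2[C@H]3O[C@]3(C)C#CI)cc1 | intermediate
29 | (2Z,4R,5R,6S,8S,10R)-10,13-diacetoxy-4,5-epoxy-2-iodo-1-[(4-methoxybenzyl)oxy]-8-tigloyloxy-1,2-secogermacra-2,7(11)-dien-12,6-olide | COc1ccc(COC[C@](C)(OC(C)=O)C[C@H](OC(=O)/C(C)=C/C)C2=C(COC(C)=O)C(=O)O[C@@H]2[C@H]3O[C@]3(C)/C=C\I)cc1 | intermediate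
30 | (2Z,4R,5R,6S,8S,10R)-10,13-diacetoxy-4,5-epoxy-1-hydroxy-2-iodo-8-tigloyloxy-1,2-secogermacra-2,7(11)-dien-12,6-olide | OC[C@](C)(OC(C)=O)C[C@H](OC(=O)/C(C)=C/C)C1=C(COC(C)=O)C(=O)O[C@@H]1[C@H]2O[C@]2(C)/C=C\I | intermediate
31 | (2Z,4R,5R,6S,8S,10R)-10,13-diacetoxy-4,5-epoxy-2-iodo-1-oxo-8-tigloyloxy-1,2-secogermacra-2,7(11)-dien-12,6-olide | O=C[C@](C)(OC(C)=O)C[C@H](OC(=O)/C(C)=C/C)C1=C(COC(C)=O)C(=O)O[C@@H]1[C@H]2O[C@]2(C)/C=C\I | intermediate
32 | C2 vinylchromium dichloride derived from 31 | O=C[C@](C)(OC(C)=O)C[C@H](OC(=O)/C(C)=C/C)C1=C(COC(C)=O)C(=O)O[C@@H]1[C@H]2O[C@]2(C)/C=C\[Cr](Cl)Cl | intermediate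
33 | (2Z,4R,5R,6S,8S,10R)-10,13-diacetoxy-4,5-epoxy-1-hydroxy-8-tigloyloxygermacra-2,7(11)-dien-12,6-olide (both C1 epimers) | OC1/C=C\[C@@]2(C)O[C@@H]2[C@H]2OC(=O)C(COC(C)=O)=C2[C@@H](OC(=O)/C(C)=C/C)C[C@@]1(C)OC(C)=O | intermediate
34 | (4R,5R,6S,8S,10R)-10,13-diacetoxy-4,5-epoxy-1-hydroxy-8-tigloyloxygermacr-7(11)-en-12,6-olide (both C1 epimers) | OC1CC[C@@]2(C)O[C@@H]2[C@H]2OC(=O)C(COC(C)=O)=C2[C@@H](OC(=O)/C(C)=C/C)C[C@@]1(C)OC(C)=O | intermediate
35 | CNP0175424.1, (4R,5R,6S,8S,10R)-10,13-diacetoxy-4,5-epoxy-1-oxo-8-tigloyloxygermacr-7(11)-en-12,6-olide | C/C=C(\C)C(=O)O[C@H]1C[C@@](C)(OC(C)=O)C(=O)CC[C@@]2(C)O[C@@H]2[C@H]2OC(=O)C(COC(C)=O)=C12 | target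

## Step count and risks

Total steps: 25 (6 to fragment B, 7 to fragment A, 12 from the coupling to the target). Longest linear sequence: 19 steps (11 → 35, steps 7–13 and 14–25).

**Step 23, closure of the ten-membered ring.** The vinylchromium addition to a hindered α-acetoxy aldehyde at high dilution may be slow, may oligomerise, or may allow acetate migration to the new C1 alkoxide. The fallback closes the ring by metathesis at C2=C3 instead. It sets out from 27: AgNO3-catalysed protodesilylation in aqueous acetone gives the terminal alkyne F1, and semi-hydrogenation over Pd/CaCO3–Pb(OAc)2 with quinoline gives the vinyl oxirane F2. DDQ then frees the primary alcohol F3, and Dess–Martin oxidation gives the aldehyde F4. Chemoselective addition of vinyl bromide with CrCl2/NiCl2 gives the allylic alcohol F5, and ring-closing metathesis with the second-generation Grubbs catalyst at high dilution returns to the route at 33.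

**Step 18, regiochemistry of the dehydration.** The sulfamate can also eliminate toward C13 and give an exocyclic enol acetate. The fallback uses a selenoxide elimination, which does not run toward an oxygen-bearing carbon. It sets out from 22: tigloylation of the C8 hydroxyl gives the tiglate F6. Acetoxyselenenylation of the exocyclic methylene (PhSeBr, AgOAc, AcOH) puts selenium on C11 from the face cis to H7 and acetate on C13 to give the selenide F7. H2O2/pyridine oxidises this to the selenoxide F8, whose syn-elimination with H7 returns to the route at 27.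

**Step 14, the Barbier coupling.** The C8 configuration rests on a chair transition-state argument and the free C8 alkoxide could attack the lactone. The fallback corrects the stereocentre by SN2 inversion instead of relying on the allylation. It sets out from 20 and 10: if the coupling gives mainly the 8R adduct F9, this is dihydroxylated as in step 15 to the 8R triol F10 and acetylated as in step 16 to the 8R monoacetate F11. Mitsunobu esterification with tiglic acid (PPh3, DIAD) then inverts C8 and returns to the route at 25.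

## Further compounds

F1 | step 23 | terminal alkyne | COc1ccc(COC[C@](C)(OC(C)=O)C[C@H](OC(=O)/C(C)=C/C)C2=C(COC(C)=O)C(=O)O[C@@H]2[C@H]3O[C@]3(C)C#C)cc1
F2 | step 23 | vinyl oxirane | COc1ccc(COC[C@](C)(OC(C)=O)C[C@H](OC(=O)/C(C)=C/C)C2=C(COC(C)=O)C(=O)O[C@@H]2[C@H]3O[C@]3(C)C=C)cc1
F3 | step 23 | primary alcohol | OC[C@](C)(OC(C)=O)C[C@H](OC(=O)/C(C)=C/C)C1=C(COC(C)=O)C(=O)O[C@@H]1[C@H]2O[C@]2(C)C=C
F4 | step 23 | aldehyde | O=C[C@](C)(OC(C)=O)C[C@H](OC(=O)/C(C)=C/C)C1=C(COC(C)=O)C(=O)O[C@@H]1[C@H]2O[C@]2(C)C=C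
F5 | step 23 | allylic alcohol | C=CC(O)[C@](C)(OC(C)=O)C[C@H](OC(=O)/C(C)=C/C)C1=C(COC(C)=O)C(=O)O[C@@H]1[C@H]2O[C@]2(C)C=C
F6 | step 18 | tiglate | COc1ccc(COC[C@](C)(OC(C)=O)C[C@H](OC(=O)/C(C)=C/C)[C@@H]2[C@H](OC(=O)C2=C)[C@H]3O[C@]3(C)C#C[Si](C)(C)C)cc1
F7 | step 18 | selenide | COc1ccc(COC[C@](C)(OC(C)=O)C[C@H](OC(=O)/C(C)=C/C)[C@@H]2[C@H](OC(=O)[C@]2([Se]c4ccccc4)COC(C)=O)[C@H]3O[C@]3(C)C#C[Si](C)(C)C)cc1
F8 | step 18 | selenoxide | COc1ccc(COC[C@](C)(OC(C)=O)C[C@H](OC(=O)/C(C)=C/C)[C@@H]2[C@H](OC(=O)[C@]2([Se](=O)c4ccccc4)COC(C)=O)[C@H]3O[C@]3(C)C#C[Si](C)(C)C)cc1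
F9 | step 14 | 8R adduct | COc1ccc(COC[C@](C)(OC(C)=O)C[C@@H](O)[C@@H]2[C@H](OC(=O)C2=C)[C@H]3O[C@]3(C)C#C[Si](C)(C)C)cc1
F10 | step 14 | 8R triol | COc1ccc(COC[C@](C)(OC(C)=O)C[C@@H](O)[C@@H]2[C@H](OC(=O)[C@]2(O)CO)[C@H]3O[C@]3(C)C#C[Si](C)(C)C)cc1
F11 | step 14 | 8R monoacetate | COc1ccc(COC[C@](C)(OC(C)=O)C[C@@H](O)[C@@H]2[C@H](OC(=O)[C@]2(O)COC(C)=O)[C@H]3O[C@]3(C)C#C[Si](C)(C)C)cc1
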